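## The problem

- The target is a C2-symmetric C40 carotenoid. An all-E nonaene chain (C7 to C7') carries at each end a saturated 1,1,5-trimethylcyclohexane ring, joined to the chain only through the C6–C7 single bond.
- Each ring holds four contiguous stereocentres, (3R,4S,5R,6R), next to the quaternary C1. The chain at C6 and the methyl at C5 are trans-diequatorial. The sulfated oxygen at C4 is equatorial and trans to the C5 methyl. The free hydroxyl at C3 is axial, cis to O4 and syn-axial to one C1 methyl.
- C5 is the centre that must be set absolutely. C6 follows from it as the stable trans isomer, and the pair fixes the chair. The chair then decides C3, because hydride can only arrive from the face away from the axial C1 methyl, and C4, where the equatorial ether is the stable epimer.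
- The two ring oxygens are vicinal and cis but end differently, one as a hydrogen sulfate and one free, so they must be told apart well before the end.
- The nonaene does not survive strong acid, oxidants, halogen or light. The sulfate half-esters are acid-labile, ionic and incompatible with carbanion chemistry. The chain should therefore be attached late and sulfur introduced last.
- The ring invites a short construction: C1(CH3)2–C2–C3(O)–C4 is the carbon skeleton of mesityl oxide (1) and CH3–C5–C6–C7 is a crotonyl unit, so the ring with its C3 oxygen is their formal [4+2] adduct.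

## Retrosynthesis

Carotenoid numbering is used for all positions (ring C1–C6, chain C7–C15, primes for the second half).

**O–S and O–Si bonds.** The sulfate esters of 26 are cut first, which leads through the bis(TBS) disulfate 24 to the 4,4'-diol 22 and on to the fully silylated carotene 20 (O4 as TES, O3 as TBS). Sulfating a free tetrol would rest only on the steric difference between an equatorial and an axial hydroxyl. Two silyl ethers of different lability make the regiochemistry a matter of protecting-group order. The forward steps must remove TES beside TBS, sulfate a secondary alcohol on a polyene, and take off a hindered TBS ether without touching the sulfate.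

**C7=C8 and C7'=C8'.** Cutting both disubstituted double bonds of 20 gives two molecules of the ring sulfone 17 and the C20 dialdehyde 18. This cut separates all ring stereochemistry from the polyene, uses one commercial polyene for C8–C8', and needs the same coupling twice. Cuts deeper in the chain (C9–C10, C11–C12, C15–C15') would require polyene fragments that have to be made. The forward reaction is a twofold E-selective olefination with a β-branched sulfone anion.

**C7–S and the acyl group.** Sulfone 17 goes back through sulfide 16 to the primary alcohol 15, and 15 to the imide 14 by reductive removal of the oxazolidinone. C7 thus stays at the acid oxidation level until the ring is finished, and nothing acidic sits at C7 during the enolate chemistry.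

**C3–O and C4–O.** Imide 14 is simplified by removing the O3 silyl group (13), the C3 hydride (12), the C4 configuration (11) and the C4 oxygen (enol ether 9), which arrives at ketone 8. A ketone at C3 is the right handle because the target needs hydrogen, not oxygen, delivered to C3 from the open face. Dihydroxylation of a C3=C4 alkene would add both oxygens anti to the axial C1 methyl, which is the wrong face. The forward steps must oxygenate C4 and not C2, equilibrate C4 to the equatorial ether, and reduce from the equatorial direction.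

**C4–C5 and C1–C6.** Ketone 8 is cut into the silyl dienol ether 2 and the crotonyl imide 5. Both ring bonds, the quaternary carbon, C5 and C6 then come from one step and two small achiral pieces. The other [4+2] cut, C1–C2 and C5–C6, leaves no oxygen at C3. The forward reaction must add the CH2 terminus of 2 to the β-carbon of 5 with control of the absolute configuration and then close the enolate onto a β,β-disubstituted enone.

**Building blocks.** Diene 2 comes from mesityl oxide 1 by kinetic enol silylation. Imide 5 comes from oxazolidinone 3 and crotonyl chloride 4.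

## Roads not taken

**Alternative 1:** The ring is taken from the chiral pool. Natural quinic acid A3 is degraded to the cis-fused acetonide enone A2, which already holds O3 and O4 in the absolute and relative configuration of the target.
- Key step: Me2CuLi adds to C5 anti to the C4 oxygen, and the C1=C6 enolate is trapped by CH2O anti to the new methyl. This forms C5–CH3 and C6–C7 and gives A1; no ring closes.
- Merits: both oxygen stereocentres are bought, not made. There is no asymmetric catalyst, no question of which α-carbon is oxygenated, and no C4 epimer to equilibrate. In these respects this road is better than the chosen one.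
- Weak points: A1 has a ketone at C1 where the target has C(CH3)2. Geminal dimethylation beside an enolisable C6 that carries a β-hydroxymethyl group invites retro-aldol cleavage and dehydration. It needs either Me2TiCl2 on a sensitive substrate or a three-step methylenation, cyclopropanation and hydrogenolysis. The acetonide does not tell O3 from O4, and A2 itself costs several steps from A3.
- Comparison: the chosen plan makes the quaternary carbon with both methyls and the whole ring in one step, and its C3 ketone delivers O3 and O4 one after the other, already differentiated. It pays with catalyst-controlled absolute configuration and a C4 oxygenation that is less certain than the stereochemistry of A1.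

**Alternative 2:** The cut is at C9–CH3 and C10–C11 on both sides.
- Key step: two molecules of the ring enyne A5 undergo syn-methylalumination (AlMe3, catalytic Cp2ZrCl2). The alkenylalanes are coupled in the same flask with the pentaene diiodide A6 (Pd(PPh3)4, ZnCl2) to give the tetrakis(silyl) ether A4.
- Merits: the trisubstituted 9,10 bond is fixed by syn-carbometalation and the 11,12 bond by a stereoretentive coupling. This geometric control is better than that of the olefination in the chosen plan.
- Weak points: the step solves the chain, which is not the hard part. A5 needs the same four ring stereocentres as 17 and, in addition, C7–C10 built on as an E-enyne. A6 is a light-sensitive diiodide that must be made, whereas 18 is bought. The four identical silyl ethers of A4 leave the O3/O4 problem open.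
- Comparison: the chosen plan forms only the two disubstituted 7,8 bonds, which favour E and can be equilibrated thermally, and it is several steps shorter.

**Alternative 3:** The cut is at C1–C2 and C5–C6.
- Key step: Diels–Alder reaction of (E)-penta-1,3-diene A8 with the trifluoroethyl 3-methylbut-2-enoate A9 under a chiral oxazaborolidinium Lewis acid activated by AlBr3, giving the cis (endo) cyclohexene ester A7.
- Merits: a concerted, well-understood reaction with dependable regiochemistry and catalyst control. Ring, quaternary carbon, C5 and C6 arise in one step. The double bond sits between C3 and C4 without ambiguity, so the regiochemical question of step 4 of the chosen plan does not arise; here this road is better.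
- Weak points: a β,β-dimethyl enoate is among the poorest dienophiles and the diene is unactivated. The endo adduct is the C6 epimer and must be equilibrated. Above all, the alkene must become a cis-diol on the face syn to the axial C1 methyl, whereas OsO4 would add anti to it and give both centres wrong and undifferentiated.
- Comparison: the chosen plan has a C3 ketone, which lets hydrogen arrive from the open face, as the target requires, and introduces O3 and O4 in separate steps.

Key step: step 3

**Remarks and assumptions**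

- The target is drawn as the free bis(hydrogen sulfate). The sulfate half-esters are made and handled as salts, and the acid form is written for 24 and 26.
- (R,R)-t-Bu-box is 2,2'-(propane-2,2-diyl)bis[(4R)-4-tert-butyl-4,5-dihydro-1,3-oxazole]. Its sense of induction is taken from the square-planar chelate model. If the opposite sense is found, the (S,S) ligand is used and nothing else changes.
- The descriptor of the methyl-bearing ring carbon changes from S (7–9) to R (from 11 on) because the new oxygen changes priorities. No centre is inverted except C4 in step 6.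
- All operations from step 12 on are run with exclusion of light and air.

## Route

Step 1
Reactants: 1 mesityl oxide
Product: 2 4-methyl-2-(trimethylsilyloxy)penta-1,3-diene
Conditions: LiN(i-Pr)2, THF, −78 °C; Me3SiCl, −78 °C → rt
Reagents that add atoms: chlorotrimethylsilane, C[Si](C)(C)Cl
Why: Kinetic deprotonation of an enone by a lithium amide removes an α' (methyl) proton, and O-silylation of the cross-conjugated dienolate gives the 2-silyloxydiene (kinetic silyl enol ether formation).

Step 2
Reactants: 3 1,3-oxazolidin-2-one; 4 (E)-but-2-enoyl chloride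
Product: 5 3-[(E)-but-2-enoyl]-1,3-oxazolidin-2-one
Conditions: n-BuLi, THF, −78 °C; then 4, −78 → 0 °C
Reagents that add atoms: none
Why: N-Acylation of the lithiated oxazolidinone by an acid chloride is the standard entry to N-enoyl imides; the E double bond is not touched.

Step 3
Reactants: 2 4-methyl-2-(trimethylsilyloxy)penta-1,3-diene; 5 3-[(E)-but-2-enoyl]-1,3-oxazolidin-2-one
Product: 8 3-[(1R,6S)-2,2,6-trimethyl-4-oxocyclohexane-1-carbonyl]-1,3-oxazolidin-2-one, via open-chain Michael adduct 6 (not isolated), via ring silyl enol ether 7 (not isolated)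
Conditions: [Cu((R,R)-t-Bu-box)](SbF6)2 (10 mol%), CH2Cl2, −40 → 0 °C; then 1 M HCl, THF, 0 °C
Reagents that add atoms: none
Why: Proposed new method: the imide chelates divalent copper through both carbonyl oxygens in its s-cis form, and the terminal CH2 of 2 adds to its β-carbon (Mukaiyama–Michael), giving a copper-bound imide enolate and a silyl-activated β,β-dimethyl enone, written in its silyl-transferred form as 6. The enolate carbon (C6) then adds to C1 of that enone in a 6-endo-trig Michael closure, which makes the ring and the quaternary carbon, leaves silicon on the C3 oxygen (7) and frees the catalyst; acid hydrolysis gives ketone 8. The closest known reaction types are the copper–bis(oxazoline)-catalysed Mukaiyama–Michael addition of enol silanes to N-enoyl oxazolidinones, the Diels–Alder reactions of this crotonyl imide with the same catalyst class, and the Lewis-acid-promoted stepwise [4+2] annulation of 4,4-disubstituted 2-silyloxydienes; their union in one enantioselective catalytic step has not been shown. The stepwise path matters because the Z-methyl of 2 disfavours the s-cis diene that a concerted cycloaddition needs, whereas the first bond can form from any conformer and closure only needs rotation in the cationic intermediate. C5 is controlled by the ligand: in the square-planar chelate the tert-butyl group of the (R,R) ligand covers one face of the imide, so the nucleophile adds to the β-Re face, the mirror image of the sense known for the (S,S) catalyst, and gives the S centre of 8. C6 follows C5 in the chair-like closure that places the acyl group and the C5 methyl trans-diequatorial, and this is also the thermodynamic isomer. The step needs C-attack through the CH2 terminus of the diene (its only enol ether carbon) and closure through carbon, not oxygen, of the enolate; O-closure would give a dihydropyran that can reopen under the Lewis acid, whereas C-closure is irreversible.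

Step 4
Reactants: 8 3-[(1R,6S)-2,2,6-trimethyl-4-oxocyclohexane-1-carbonyl]-1,3-oxazolidin-2-one
Product: 9 3-[(1R,2S)-2,6,6-trimethyl-4-(triethylsilyloxy)cyclohex-3-ene-1-carbonyl]-1,3-oxazolidin-2-one
Conditions: LiN(i-Pr)2, Et3SiCl (in situ), THF, −78 °C
Reagents that add atoms: chlorotriethylsilane, CC[Si](Cl)(CC)CC
Why: Kinetic enolisation with in situ O-silylation; the imide α-hydrogen at C6 is not removed because allylic 1,3-strain keeps it out of alignment with the acyl π-system. Of the two ring methylenes, C4 (tertiary neighbour) should be deprotonated faster than the neopentyl-type C2, though probably not exclusively.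

Step 5
Reactants: 9 3-[(1R,2S)-2,6,6-trimethyl-4-(triethylsilyloxy)cyclohex-3-ene-1-carbonyl]-1,3-oxazolidin-2-one
Product: 11 3-[(1R,5R,6R)-2,2,6-trimethyl-4-oxo-5-(triethylsilyloxy)cyclohexane-1-carbonyl]-1,3-oxazolidin-2-one, via silyloxy epoxide 10 (not isolated)
Conditions: mCPBA, CH2Cl2, −20 → 0 °C
Reagents that add atoms: 3-chloroperoxybenzoic acid, O=C(OO)c1cccc(Cl)c1
Why: Rubottom oxidation: the peracid epoxidises the enol ether on the face away from the axial C1 methyl, and the silyloxy epoxide opens with 1,4-silyl shift to the α-silyloxy ketone. The new C4–O bond is therefore expected axial and cis to the C5 methyl; step 6 corrects this centre.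

Step 6
Reactants: 11 3-[(1R,5R,6R)-2,2,6-trimethyl-4-oxo-5-(triethylsilyloxy)cyclohexane-1-carbonyl]-1,3-oxazolidin-2-one
Product: 12 3-[(1R,5S,6R)-2,2,6-trimethyl-4-oxo-5-(triethylsilyloxy)cyclohexane-1-carbonyl]-1,3-oxazolidin-2-one
Conditions: DBU (0.5 equiv), MeCN, rt → 40 °C
Reagents that add atoms: none
Why: Base-mediated epimerisation through the C3=C4 enolate; because O4 is silylated only C4 can invert (no ketol transposition). The equatorial ether avoids two syn-axial hydrogens and is favoured in a polar solvent, so it should predominate; the remaining axial epimer is separated and resubmitted.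

Step 7
Reactants: 12 3-[(1R,5S,6R)-2,2,6-trimethyl-4-oxo-5-(triethylsilyloxy)cyclohexane-1-carbonyl]-1,3-oxazolidin-2-one
Product: 13 3-[(1R,4R,5S,6R)-4-hydroxy-2,2,6-trimethyl-5-(triethylsilyloxy)cyclohexane-1-carbonyl]-1,3-oxazolidin-2-one
Conditions: LiBH(s-Bu)3, THF, −78 °C; then H2O, −78 → 0 °C
Reagents that add atoms: none
Why: Diastereoselective ketone reduction with a bulky trialkylborohydride: the axial trajectory is closed by the syn-axial C1 methyl, so hydride enters equatorially and gives the axial C3 alcohol cis to O4. The hindered imide is not reduced at −78 °C.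

Step 8
Reactants: 13 3-[(1R,4R,5S,6R)-4-hydroxy-2,2,6-trimethyl-5-(triethylsilyloxy)cyclohexane-1-carbonyl]-1,3-oxazolidin-2-one
Product: 14 3-[(1R,4R,5S,6R)-4-(tert-butyldimethylsilyloxy)-2,2,6-trimethyl-5-(triethylsilyloxy)cyclohexane-1-carbonyl]-1,3-oxazolidin-2-one
Conditions: t-BuMe2SiOTf, 2,6-lutidine, CH2Cl2, 0 °C → rt
Reagents that add atoms: tert-butyldimethylsilyl trifluoromethanesulfonate, CC(C)(C)[Si](C)(C)OS(=O)(=O)C(F)(F)F
Why: A silyl triflate with a hindered pyridine base silylates even this axial, flanked alcohol. TBS on O3 beside TES on O4 gives the two oxygens different lability.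

Step 9
Reactants: 14 3-[(1R,4R,5S,6R)-4-(tert-butyldimethylsilyloxy)-2,2,6-trimethyl-5-(triethylsilyloxy)cyclohexane-1-carbonyl]-1,3-oxazolidin-2-one
Product: 15 [(1R,4R,5S,6R)-4-(tert-butyldimethylsilyloxy)-2,2,6-trimethyl-5-(triethylsilyloxy)cyclohexyl]methanol
Conditions: LiBH4, H2O (1 equiv), Et2O, 0 °C → rt
Reagents that add atoms: none
Why: Reductive cleavage of the N-acyl oxazolidinone by borohydride gives the primary alcohol and returns the auxiliary; the silyl ethers and the non-enolisable C6 centre are unaffected.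

Step 10
Reactants: 15 [(1R,4R,5S,6R)-4-(tert-butyldimethylsilyloxy)-2,2,6-trimethyl-5-(triethylsilyloxy)cyclohexyl]methanol
Product: 16 5-({[(1R,4R,5S,6R)-4-(tert-butyldimethylsilyloxy)-2,2,6-trimethyl-5-(triethylsilyloxy)cyclohexyl]methyl}sulfanyl)-1-phenyl-1H-tetrazole
Conditions: 1-phenyl-1H-tetrazole-5-thiol, PPh3, DIAD, THF, 0 °C → rt
Reagents that add atoms: 1-phenyl-1H-tetrazole-5-thiol, Sc1nnnn1-c1ccccc1
Why: Mitsunobu thioetherification: the activated primary alcohol is displaced by the acidic tetrazole thiol; no stereocentre is involved.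

Step 11
Reactants: 16 5-({[(1R,4R,5S,6R)-4-(tert-butyldimethylsilyloxy)-2,2,6-trimethyl-5-(triethylsilyloxy)cyclohexyl]methyl}sulfanyl)-1-phenyl-1H-tetrazole
Product: 17 5-({[(1R,4R,5S,6R)-4-(tert-butyldimethylsilyloxy)-2,2,6-trimethyl-5-(triethylsilyloxy)cyclohexyl]methyl}sulfonyl)-1-phenyl-1H-tetrazole
Conditions: (NH4)6Mo7O24·4H2O (cat.), 30% H2O2, EtOH, 0 °C → rt
Reagents that add atoms: hydrogen peroxide, OO
Why: Molybdate-catalysed peroxide oxidation takes the sulfide to the sulfone; the molecule has no alkene and the hindered silyl ethers tolerate the weakly acidic medium.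

Step 12
Reactants: 17 5-({[(1R,4R,5S,6R)-4-(tert-butyldimethylsilyloxy)-2,2,6-trimethyl-5-(triethylsilyloxy)cyclohexyl]methyl}sulfonyl)-1-phenyl-1H-tetrazole (2.4 equiv); 18 crocetin dialdehyde
Product: 20 (3R,4S,5R,6R,3'R,4'S,5'R,6'R)-3,3'-bis(tert-butyldimethylsilyloxy)-4,4'-bis(triethylsilyloxy)-5,6,5',6'-tetrahydro-β,β-carotene, via half-coupled C30 aldehyde 19 (not isolated)
Conditions: KN(SiMe3)2, THF, −78 → 0 °C, dark
Reagents that add atoms: none
Why: Twofold Julia–Kocienski olefination: the potassium sulfonyl carbanion adds to each aldehyde, and Smiles rearrangement with loss of SO2 and the tetrazolone gives the disubstituted C7=C8 bonds. The phenyltetrazolyl sulfone and the potassium base favour E, and any Z content at these bonds can be equilibrated thermally to the all-E isomer.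

Step 13
Reactants: 20 (3R,4S,5R,6R,3'R,4'S,5'R,6'R)-3,3'-bis(tert-butyldimethylsilyloxy)-4,4'-bis(triethylsilyloxy)-5,6,5',6'-tetrahydro-β,β-carotene
Product: 22 (3R,4S,5R,6R,3'R,4'S,5'R,6'R)-3,3'-bis(tert-butyldimethylsilyloxy)-5,6,5',6'-tetrahydro-β,β-carotene-4,4'-diol, via mono-desilylated carotenol 21 (not isolated)
Conditions: pyridinium p-toluenesulfonate (cat.), MeOH/CH2Cl2, 0 °C, dark
Reagents that add atoms: none
Why: Mild acid-catalysed methanolysis removes the secondary triethylsilyl ethers far faster than the hindered axial TBS ethers, so only O4 is freed; the polyene tolerates the buffered acid in the cold.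

Step 14
Reactants: 22 (3R,4S,5R,6R,3'R,4'S,5'R,6'R)-3,3'-bis(tert-butyldimethylsilyloxy)-5,6,5',6'-tetrahydro-β,β-carotene-4,4'-diol
Product: 24 (3R,4S,5R,6R,3'R,4'S,5'R,6'R)-3,3'-bis(tert-butyldimethylsilyloxy)-5,6,5',6'-tetrahydro-β,β-carotene-4,4'-diyl bis(hydrogen sulfate), via carotenol monosulfate 23 (not isolated)
Conditions: SO3·pyridine, pyridine, rt, dark
Reagents that add atoms: sulfur trioxide–pyridine complex, O=S(=O)([O-])[n+]1ccccc1
Why: O-Sulfation of a secondary alcohol with a sulfur trioxide–amine complex; O3 is silylated, so only O4 can react, and the basic medium protects the polyene.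

Step 15
Reactants: 24 (3R,4S,5R,6R,3'R,4'S,5'R,6'R)-3,3'-bis(tert-butyldimethylsilyloxy)-5,6,5',6'-tetrahydro-β,β-carotene-4,4'-diyl bis(hydrogen sulfate)
Product: 26 (3R,4S,5R,6R,3'R,4'S,5'R,6'R)-5,6,5',6'-tetrahydro-β,β-carotene-3,4,3',4'-tetrol 4,4'-bis(hydrogen sulfate), via mono-desilylated disulfate 25 (not isolated)
Conditions: Bu4NF, THF, rt → 40 °C, dark; ion exchange
Reagents that add atoms: none
Why: Fluoride-mediated desilylation; sulfate half-ester anions are inert to fluoride and, being cis to the O3 oxygen, cannot be displaced by it, so only the Si–O bonds break.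

## Compound list

1 | mesityl oxide (4-methylpent-3-en-2-one) | CC(C)=CC(C)=O | starting material
2 | 4-methyl-2-(trimethylsilyloxy)penta-1,3-diene | CC(C)=CC(=C)O[Si](C)(C)C | intermediate
3 | 1,3-oxazolidin-2-one | O=C1NCCO1 | starting material
4 | (E)-but-2-enoyl chloride | C/C=C/C(Cl)=O | starting material
5 | 3-[(E)-but-2-enoyl]-1,3-oxazolidin-2-one | C/C=C/C(=O)N1CCOC1=O | intermediate
6 | 3-[(3S)-3,7-dimethyl-5-oxo-1-(trimethylsilyloxy)octa-1,6-dien-1-yl]-1,3-oxazolidin-2-one (open-chain Michael adduct, silyl-transferred form) | CC(C)=CC(=O)C[C@H](C)C=C(O[Si](C)(C)C)N1CCOC1=O | intermediate (not isolated)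
7 | 3-[(1R,6S)-2,2,6-trimethyl-4-(trimethylsilyloxy)cyclohex-3-ene-1-carbonyl]-1,3-oxazolidin-2-one | O=C(N1CCOC1=O)[C@@H]1[C@@H](C)CC(O[Si](C)(C)C)=CC1(C)C | intermediate (not isolated)
8 | 3-[(1R,6S)-2,2,6-trimethyl-4-oxocyclohexane-1-carbonyl]-1,3-oxazolidin-2-one (acyl and methyl trans) | O=C(N1CCOC1=O)[C@@H]1[C@@H](C)CC(=O)CC1(C)C | intermediate
9 | 3-[(1R,2S)-2,6,6-trimethyl-4-(triethylsilyloxy)cyclohex-3-ene-1-carbonyl]-1,3-oxazolidin-2-one | O=C(N1CCOC1=O)[C@@H]1[C@@H](C)C=C(O[Si](CC)(CC)CC)CC1(C)C | intermediate
10 | epoxide of 9 at the enol ether double bond, oxirane oxygen cis to the neighbouring ring methyl: 3-[2,4,4-trimethyl-6-(triethylsilyloxy)-7-oxabicyclo[4.1.0]heptane-3-carbonyl]-1,3-oxazolidin-2-one | O=C(N1CCOC1=O)[C@@H]1[C@@H](C)[C@H]2O[C@@]2(O[Si](CC)(CC)CC)CC1(C)C | intermediate (not isolated)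
11 | 3-[(1R,5R,6R)-2,2,6-trimethyl-4-oxo-5-(triethylsilyloxy)cyclohexane-1-carbonyl]-1,3-oxazolidin-2-one (silyloxy axial, cis to the neighbouring methyl) | O=C(N1CCOC1=O)[C@@H]1[C@@H](C)[C@@H](O[Si](CC)(CC)CC)C(=O)CC1(C)C | intermediate
12 | 3-[(1R,5S,6R)-2,2,6-trimethyl-4-oxo-5-(triethylsilyloxy)cyclohexane-1-carbonyl]-1,3-oxazolidin-2-one (silyloxy equatorial, trans to the neighbouring methyl) | O=C(N1CCOC1=O)[C@@H]1[C@@H](C)[C@H](O[Si](CC)(CC)CC)C(=O)CC1(C)C | intermediate
13 | 3-[(1R,4R,5S,6R)-4-hydroxy-2,2,6-trimethyl-5-(triethylsilyloxy)cyclohexane-1-carbonyl]-1,3-oxazolidin-2-one | O=C(N1CCOC1=O)[C@@H]1[C@@H](C)[C@H](O[Si](CC)(CC)CC)[C@H](O)CC1(C)C | intermediate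
14 | 3-[(1R,4R,5S,6R)-4-(tert-butyldimethylsilyloxy)-2,2,6-trimethyl-5-(triethylsilyloxy)cyclohexane-1-carbonyl]-1,3-oxazolidin-2-one | O=C(N1CCOC1=O)[C@@H]1[C@@H](C)[C@H](O[Si](CC)(CC)CC)[C@H](O[Si](C)(C)C(C)(C)C)CC1(C)C | intermediate
15 | [(1R,4R,5S,6R)-4-(tert-butyldimethylsilyloxy)-2,2,6-trimethyl-5-(triethylsilyloxy)cyclohexyl]methanol | OC[C@@H]1[C@@H](C)[C@H](O[Si](CC)(CC)CC)[C@H](O[Si](C)(C)C(C)(C)C)CC1(C)C | intermediate
16 | 5-({[(1R,4R,5S,6R)-4-(tert-butyldimethylsilyloxy)-2,2,6-trimethyl-5-(triethylsilyloxy)cyclohexyl]methyl}sulfanyl)-1-phenyl-1H-tetrazole | C(Sc1nnnn1-c1ccccc1)[C@@H]1[C@@H](C)[C@H](O[Si](CC)(CC)CC)[C@H](O[Si](C)(C)C(C)(C)C)CC1(C)C | intermediate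
17 | 5-({[(1R,4R,5S,6R)-4-(tert-butyldimethylsilyloxy)-2,2,6-trimethyl-5-(triethylsilyloxy)cyclohexyl]methyl}sulfonyl)-1-phenyl-1H-tetrazole | O=S(=O)(C[C@@H]1[C@@H](C)[C@H](O[Si](CC)(CC)CC)[C@H](O[Si](C)(C)C(C)(C)C)CC1(C)C)c1nnnn1-c1ccccc1 | intermediate
18 | crocetin dialdehyde, (2E,4E,6E,8E,10E,12E,14E)-2,6,11,15-tetramethylhexadeca-2,4,6,8,10,12,14-heptaenedial | O=C/C(C)=C/C=C/C(C)=C/C=C/C=C(C)/C=C/C=C(C)/C=O | starting material
19 | (3R,4S,5R,6R)-3-(tert-butyldimethylsilyloxy)-4-(triethylsilyloxy)-5,6-dihydro-8'-apo-β-caroten-8'-al (all-E) | O=C/C(C)=C/C=C/C(C)=C/C=C/C=C(C)/C=C/C=C(C)/C=C/[C@@H]1[C@@H](C)[C@H](O[Si](CC)(CC)CC)[C@H](O[Si](C)(C)C(C)(C)C)CC1(C)C | intermediate (not isolated)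
20 | (3R,4S,5R,6R,3'R,4'S,5'R,6'R)-3,3'-bis(tert-butyldimethylsilyloxy)-4,4'-bis(triethylsilyloxy)-5,6,5',6'-tetrahydro-β,β-carotene (all-E) | CC(/C=C/C=C(C)/C=C/[C@@H]1[C@@H](C)[C@H](O[Si](CC)(CC)CC)[C@H](O[Si](C)(C)C(C)(C)C)CC1(C)C)=C\C=C\C=C(C)\C=C\C=C(C)\C=C\[C@@H]1[C@@H](C)[C@H](O[Si](CC)(CC)CC)[C@H](O[Si](C)(C)C(C)(C)C)CC1(C)C | intermediate
21 | (3R,4S,5R,6R,3'R,4'S,5'R,6'R)-3,3'-bis(tert-butyldimethylsilyloxy)-4'-(triethylsilyloxy)-5,6,5',6'-tetrahydro-β,β-caroten-4-ol | CC(/C=C/C=C(C)/C=C/[C@@H]1[C@@H](C)[C@H](O)[C@H](O[Si](C)(C)C(C)(C)C)CC1(C)C)=C\C=C\C=C(C)\C=C\C=C(C)\C=C\[C@@H]1[C@@H](C)[C@H](O[Si](CC)(CC)CC)[C@H](O[Si](C)(C)C(C)(C)C)CC1(C)C | intermediate (not isolated)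
22 | (3R,4S,5R,6R,3'R,4'S,5'R,6'R)-3,3'-bis(tert-butyldimethylsilyloxy)-5,6,5',6'-tetrahydro-β,β-carotene-4,4'-diol | CC(/C=C/C=C(C)/C=C/[C@@H]1[C@@H](C)[C@H](O)[C@H](O[Si](C)(C)C(C)(C)C)CC1(C)C)=C\C=C\C=C(C)\C=C\C=C(C)\C=C\[C@@H]1[C@@H](C)[C@H](O)[C@H](O[Si](C)(C)C(C)(C)C)CC1(C)C | intermediate
23 | (3R,4S,5R,6R,3'R,4'S,5'R,6'R)-3,3'-bis(tert-butyldimethylsilyloxy)-4'-hydroxy-5,6,5',6'-tetrahydro-β,β-caroten-4-yl hydrogen sulfate | CC(/C=C/C=C(C)/C=C/[C@@H]1[C@@H](C)[C@H](OS(=O)(=O)O)[C@H](O[Si](C)(C)C(C)(C)C)CC1(C)C)=C\C=C\C=C(C)\C=C\C=C(C)\C=C\[C@@H]1[C@@H](C)[C@H](O)[C@H](O[Si](C)(C)C(C)(C)C)CC1(C)C | intermediate (not isolated)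
24 | (3R,4S,5R,6R,3'R,4'S,5'R,6'R)-3,3'-bis(tert-butyldimethylsilyloxy)-5,6,5',6'-tetrahydro-β,β-carotene-4,4'-diyl bis(hydrogen sulfate) | CC(/C=C/C=C(C)/C=C/[C@@H]1[C@@H](C)[C@H](OS(=O)(=O)O)[C@H](O[Si](C)(C)C(C)(C)C)CC1(C)C)=C\C=C\C=C(C)\C=C\C=C(C)\C=C\[C@@H]1[C@@H](C)[C@H](OS(=O)(=O)O)[C@H](O[Si](C)(C)C(C)(C)C)CC1(C)C | intermediate
25 | (3R,4S,5R,6R,3'R,4'S,5'R,6'R)-3'-(tert-butyldimethylsilyloxy)-3-hydroxy-5,6,5',6'-tetrahydro-β,β-carotene-4,4'-diyl bis(hydrogen sulfate) | CC(/C=C/C=C(C)/C=C/[C@@H]1[C@@H](C)[C@H](OS(=O)(=O)O)[C@H](O)CC1(C)C)=C\C=C\C=C(C)\C=C\C=C(C)\C=C\[C@@H]1[C@@H](C)[C@H](OS(=O)(=O)O)[C@H](O[Si](C)(C)C(C)(C)C)CC1(C)C | intermediate (not isolated)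
26 | (3R,4S,5R,6R,3'R,4'S,5'R,6'R)-5,6,5',6'-tetrahydro-β,β-carotene-3,4,3',4'-tetrol 4,4'-bis(hydrogen sulfate), CNP0202532.2 | CC(/C=C/C=C(C)/C=C/[C@@H]1[C@@H](C)[C@H](OS(=O)(=O)O)[C@H](O)CC1(C)C)=C\C=C\C=C(C)\C=C\C=C(C)\C=C\[C@@H]1[C@@H](C)[C@H](OS(=O)(=O)O)[C@H](O)CC1(C)C | target

## Step count and the least certain steps

Total: 15 steps. Longest linear sequence: 14 steps (step 1, then steps 3 to 15). Step 2 is a one-step branch, and the C20 dialdehyde 18 enters at step 12.

**Step 3 (key step).**
- What may go wrong: the annulation may stop after the first bond. Silicon can be transferred away from the first adduct, giving the open-chain product or its dihydropyran isomer, faster than the copper enolate closes onto the hindered β,β-disubstituted enone. Facial selectivity lower than with simpler partners is the second concern.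
- Fallback, from 2 and 5 back to 8, in two known steps. The copper–bis(oxazoline) Mukaiyama–Michael addition is run alone, with (CF3)2CHOH as silyl acceptor so that the catalyst turns over. It releases 3-[(3S)-3,7-dimethyl-5-oxooct-6-enoyl]-1,3-oxazolidin-2-one F1. F1 is then closed in a separate step by soft enolisation of the imide (TiCl4, i-Pr2NEt, CH2Cl2) and intramolecular Michael addition of the titanium enolate to the enone, which gives the trans ketone 8.

**Step 4.**
- What may go wrong: poor regioselectivity of deprotonation. C2 and C4 are both ring methylenes, each next to a carbon with an equatorial methyl, and differ only by the second methyl on C1. A mixture of enol ethers, and after step 5 of C2- and C4-oxygenated ketones, would have to be separated.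
- Fallback, from 2 and 5 back to 11/12 before step 6. The C4 oxygen is moved into the nucleophile, so that the question does not arise. Rubottom oxidation of 2 (mCPBA) gives 1-hydroxy-4-methylpent-3-en-2-one F2. Silylation (Et3SiCl, imidazole) gives 4-methyl-1-(triethylsilyloxy)pent-3-en-2-one F3. Kinetic enol silylation (LiN(i-Pr)2, Me3SiCl) gives (1Z)-4-methyl-1-(triethylsilyloxy)-2-(trimethylsilyloxy)penta-1,3-diene F4. Annulation of F4 with 5 under the conditions of step 3 and hydrolysis gives the α-silyloxy ketones 11 and 12 directly. The C4 configuration is immaterial because step 6 equilibrates it. This variant rests on the same annulation with a more substituted nucleophile and also removes steps 4 and 5.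

**Step 6.**
- What may go wrong: incomplete equilibration. The equatorial preference of an α-silyloxy group is modest, because its C–O dipole then lies nearly parallel to the carbonyl dipole, so repeated separation and recycling may be needed.
- Fallback, from 11 back to 14. C4 is inverted after C3 is set. Reduction of 11 with LiBH(s-Bu)3 gives 3-[(1R,4R,5R,6R)-4-hydroxy-2,2,6-trimethyl-5-(triethylsilyloxy)cyclohexane-1-carbonyl]-1,3-oxazolidin-2-one F5. Silylation (t-BuMe2SiOTf, 2,6-lutidine) gives 3-[(1R,4R,5R,6R)-4-(tert-butyldimethylsilyloxy)-2,2,6-trimethyl-5-(triethylsilyloxy)cyclohexane-1-carbonyl]-1,3-oxazolidin-2-one F6. Selective methanolysis (pyridinium p-toluenesulfonate, MeOH) gives 3-[(1R,4R,5R,6R)-4-(tert-butyldimethylsilyloxy)-5-hydroxy-2,2,6-trimethylcyclohexane-1-carbonyl]-1,3-oxazolidin-2-one F7. Dess–Martin oxidation gives 3-[(1R,4R,6R)-4-(tert-butyldimethylsilyloxy)-2,2,6-trimethyl-5-oxocyclohexane-1-carbonyl]-1,3-oxazolidin-2-one F8. NaBH4 then attacks axially, anti to the axial α-silyloxy group and past syn-axial hydrogens only, and gives the equatorial alcohol 3-[(1R,4R,5S,6R)-4-(tert-butyldimethylsilyloxy)-5-hydroxy-2,2,6-trimethylcyclohexane-1-carbonyl]-1,3-oxazolidin-2-one F9. Silylation (Et3SiCl, imidazole) gives 14.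

**Step 9.**
- What may go wrong: hydride attack at the ring carbamate carbonyl instead of the crowded exocyclic one, since the acyl carbon sits between a quaternary and a tertiary carbon. This would open the oxazolidinone to a hydroxyethyl amide.
- Fallback, from 14 back to 15. LiOH/H2O2 is used, whose hydroperoxide anion cleaves hindered imides at the exocyclic carbonyl. It gives (1R,4R,5S,6R)-4-(tert-butyldimethylsilyloxy)-2,2,6-trimethyl-5-(triethylsilyloxy)cyclohexane-1-carboxylic acid F10, which LiAlH4 (THF, 0 °C) reduces to 15.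

**Step 12.**
- What may go wrong: slow addition of the β-branched sulfonyl carbanion to the sparingly soluble, vinylogous dialdehyde, so that the reaction stops at 19. Self-condensation of the sulfone and lowered E preference with a conjugated aldehyde are further concerns.
- Fallback, from 15 and 18 back to 20, with reversed polarity. Dess–Martin oxidation of 15 gives (1R,4R,5S,6R)-4-(tert-butyldimethylsilyloxy)-2,2,6-trimethyl-5-(triethylsilyloxy)cyclohexane-1-carbaldehyde F11. NaBH4 reduction of 18 gives (2E,4E,6E,8E,10E,12E,14E)-2,6,11,15-tetramethylhexadeca-2,4,6,8,10,12,14-heptaene-1,16-diol F12. PPh3·HBr converts F12 into [(2E,4E,6E,8E,10E,12E,14E)-2,6,11,15-tetramethylhexadeca-2,4,6,8,10,12,14-heptaene-1,16-diyl]bis(triphenylphosphonium) dibromide F13. Twofold Wittig reaction of F13 with F11 (NaOMe, CH2Cl2/MeOH), followed by thermal equilibration to the all-E isomer, gives 20.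

## Further compounds

F1 | step 3 | 3-[(3S)-3,7-dimethyl-5-oxooct-6-enoyl]-1,3-oxazolidin-2-one | CC(C)=CC(=O)C[C@H](C)CC(=O)N1CCOC1=O
F2 | step 4 | 1-hydroxy-4-methylpent-3-en-2-one | CC(C)=CC(=O)CO
F3 | step 4 | 4-methyl-1-(triethylsilyloxy)pent-3-en-2-one | CC(C)=CC(=O)CO[Si](CC)(CC)CC
F4 | step 4 | (1Z)-4-methyl-1-(triethylsilyloxy)-2-(trimethylsilyloxy)penta-1,3-diene | CC(C)=C/C(O[Si](C)(C)C)=C/O[Si](CC)(CC)CC
F5 | step 6 | 3-[(1R,4R,5R,6R)-4-hydroxy-2,2,6-trimethyl-5-(triethylsilyloxy)cyclohexane-1-carbonyl]-1,3-oxazolidin-2-one | O=C(N1CCOC1=O)[C@@H]1[C@@H](C)[C@@H](O[Si](CC)(CC)CC)[C@H](O)CC1(C)C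
F6 | step 6 | 3-[(1R,4R,5R,6R)-4-(tert-butyldimethylsilyloxy)-2,2,6-trimethyl-5-(triethylsilyloxy)cyclohexane-1-carbonyl]-1,3-oxazolidin-2-one | O=C(N1CCOC1=O)[C@@H]1[C@@H](C)[C@@H](O[Si](CC)(CC)CC)[C@H](O[Si](C)(C)C(C)(C)C)CC1(C)C
F7 | step 6 | 3-[(1R,4R,5R,6R)-4-(tert-butyldimethylsilyloxy)-5-hydroxy-2,2,6-trimethylcyclohexane-1-carbonyl]-1,3-oxazolidin-2-one | O=C(N1CCOC1=O)[C@@H]1[C@@H](C)[C@@H](O)[C@H](O[Si](C)(C)C(C)(C)C)CC1(C)C
F8 | step 6 | 3-[(1R,4R,6R)-4-(tert-butyldimethylsilyloxy)-2,2,6-trimethyl-5-oxocyclohexane-1-carbonyl]-1,3-oxazolidin-2-one | O=C(N1CCOC1=O)[C@@H]1[C@@H](C)C(=O)[C@H](O[Si](C)(C)C(C)(C)C)CC1(C)C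
F9 | step 6 | 3-[(1R,4R,5S,6R)-4-(tert-butyldimethylsilyloxy)-5-hydroxy-2,2,6-trimethylcyclohexane-1-carbonyl]-1,3-oxazolidin-2-one | O=C(N1CCOC1=O)[C@@H]1[C@@H](C)[C@H](O)[C@H](O[Si](C)(C)C(C)(C)C)CC1(C)C
F10 | step 9 | (1R,4R,5S,6R)-4-(tert-butyldimethylsilyloxy)-2,2,6-trimethyl-5-(triethylsilyloxy)cyclohexane-1-carboxylic acid | OC(=O)[C@@H]1[C@@H](C)[C@H](O[Si](CC)(CC)CC)[C@H](O[Si](C)(C)C(C)(C)C)CC1(C)C
F11 | step 12 | (1R,4R,5S,6R)-4-(tert-butyldimethylsilyloxy)-2,2,6-trimethyl-5-(triethylsilyloxy)cyclohexane-1-carbaldehyde | O=C[C@@H]1[C@@H](C)[C@H](O[Si](CC)(CC)CC)[C@H](O[Si](C)(C)C(C)(C)C)CC1(C)C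
F12 | step 12 | (2E,4E,6E,8E,10E,12E,14E)-2,6,11,15-tetramethylhexadeca-2,4,6,8,10,12,14-heptaene-1,16-diol | OC/C(C)=C/C=C/C(C)=C/C=C/C=C(C)/C=C/C=C(C)/CO
F13 | step 12 | [(2E,4E,6E,8E,10E,12E,14E)-2,6,11,15-tetramethylhexadeca-2,4,6,8,10,12,14-heptaene-1,16-diyl]bis(triphenylphosphonium) dibromide | [Br-].[Br-].c1ccccc1[P+](c1ccccc1)(c1ccccc1)C/C(C)=C/C=C/C(C)=C/C=C/C=C(C)/C=C/C=C(C)/C[P+](c1ccccc1)(c1ccccc1)c1ccccc1
A1 | alternative 1 | 2-(hydroxymethyl)-3-methyl-4,5-(isopropylidenedioxy)cyclohexanone (hydroxymethyl trans to methyl, methyl trans to the neighbouring oxygen) | OC[C@@H]1[C@@H](C)[C@H](OC2(C)C)[C@H](O2)CC1=O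
A2 | alternative 1 | 4,5-(isopropylidenedioxy)cyclohex-2-en-1-one (cis-fused acetonide enone from quinic acid) | C1=C[C@H](OC2(C)C)[C@H](O2)CC1=O
A3 | alternative 1 | (−)-quinic acid, (1S,3R,4S,5R)-1,3,4,5-tetrahydroxycyclohexane-1-carboxylic acid | C1[C@H]([C@H]([C@@H](C[C@@]1(C(=O)O)O)O)O)O
A4 | alternative 2 | (3R,4S,5R,6R,3'R,4'S,5'R,6'R)-3,4,3',4'-tetrakis(tert-butyldimethylsilyloxy)-5,6,5',6'-tetrahydro-β,β-carotene | CC(/C=C/C=C(C)/C=C/[C@@H]1[C@@H](C)[C@H](O[Si](C)(C)C(C)(C)C)[C@H](O[Si](C)(C)C(C)(C)C)CC1(C)C)=C\C=C\C=C(C)\C=C\C=C(C)\C=C\[C@@H]1[C@@H](C)[C@H](O[Si](C)(C)C(C)(C)C)[C@H](O[Si](C)(C)C(C)(C)C)CC1(C)C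
A5 | alternative 2 | ring enyne: (E)-but-1-en-3-ynyl group on C6 of the ring of the target (3R,4S,5R,6R), both oxygens as tert-butyldimethylsilyl ethers | C#C/C=C/[C@@H]1[C@@H](C)[C@H](O[Si](C)(C)C(C)(C)C)[C@H](O[Si](C)(C)C(C)(C)C)CC1(C)C
A6 | alternative 2 | (1E,3E,5E,7E,9E)-1,10-diiodo-3,8-dimethyldeca-1,3,5,7,9-pentaene | I/C=C/C(C)=C/C=C/C=C(C)/C=C/I
A7 | alternative 3 | 2,2,2-trifluoroethyl cis-2,6,6-trimethylcyclohex-3-ene-1-carboxylate (endo adduct) | O=C(OCC(F)(F)F)[C@H]1[C@@H](C)C=CCC1(C)C
A8 | alternative 3 | (E)-penta-1,3-diene | C=C/C=C/C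
A9 | alternative 3 | 2,2,2-trifluoroethyl 3-methylbut-2-enoate | CC(C)=CC(=O)OCC(F)(F)F
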